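The readings come from a simulation from invented constants; noise was put on by code.

The midnight run held the same charge of substrate as the flask, 0.92 M, but twice its catalyst, so I read it first.

| flask | substrate | catalyst | remark | time |
|---|---|---|---|---|
| dusk | 0.46 M | 18 mM | run made earlier |  |
| summer | 0.69 M | 18 mM | run made earlier |  |
| midnight | 0.92 M | 36 mM | run made earlier |  |
| flask | 0.92 M | 18 mM |  | 15 h |

- dusk (time / h: target / %, substrate / %): 0.833: 68.4, 4.9; 1.33: 74.8, 3.4; 2.50: 79.3, 1.7; 5.00: 74.4, 0.2; 10.0: 58.7, 0
- summer (time / h: target / %, substrate / %): 0.833: 65.3, 5.6; 1.33: 71.4, 3.5; 2.50: 76.6, 2.4; 5.00: 73.2, 0.5; 10.0: 60.0, 0.3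
- midnight (time / h: target / %, substrate / %): 0.833: 71.9, 3.3; 1.33: 75.6, 2.1; 2.50: 74.4, 1.1; 5.00: 61.3, 0.2; 10.0: 42.3, 0

(standard deviation of a reading: 0.5 percentage points)

- percent here means substrate units held: one idle adduct counts as two
- what is said of target includes idle adduct
- steps under discussion: substrate -> side product; substrate + catalyst -> catalyst + target; substrate + target <-> idle adduct; target + catalyst <-> isomer of the product + catalyst
- in an amount of target, one idle adduct counts as one target

1. time up to 15 h at which target stands highest
2. the amount of target, in percent of the substrate charged, at that time

In the first instants of the midnight run the catalysed step was fast: by 0.833 h substrate read 3.3 % and target 71.9 %. The remainder of the charge stood in neither reading, and I took part of it to be the substrate held in the idle adduct. In the middle of that run free substrate stayed low while target reached its highest reading, 75.6 % at 1.33 h. At the end, with substrate reading 0 %, target had fallen to 42.3 % at 10.0 h, which I put down to the isomer of the product.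

I then divided the rate of making target by the rate of losing it to the isomer. Both steps carry the catalyst, so time and catalyst drop out of this selectivity factor, leaving the side step apart. To hold the catalyst fixed I compared the dusk and summer runs, both at 18 mM. The highest dusk reading, 79.3 % at 0.46 M, stood above the highest summer reading, 76.6 % at 0.69 M, and the two gave 0.117 M⁻¹. This is the price of charge, the fraction of the charge lost from the peak for each mole per litre of substrate added. Each reading carries a scatter of 0.5 percentage points. For the flask I reckoned a peak of 73.9 %.

The forecast gave 74.5 % at 3.1 h, higher than my figure, on the ground that “Higher concentration lowers the peak and delays it”.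

The flask gave 75.0 % at 3.24 h, as the forecast said within its margin.

    substrate → side product (k = 4.50 × 10⁻⁵ s⁻¹)
    substrate + catalyst → catalyst + target (k = 0.0580 M⁻¹ s⁻¹)
    substrate + target ⇌ idle adduct, settled at all times (K = 17.0 M⁻¹)
    target + catalyst ⇌ isomer of the product + catalyst, rate k4*[catalyst]*[target] forward; the back reaction follows from the equilibrium constant (K = 2.30, k = 0.00104 M⁻¹ s⁻¹)

That flask peak lay 1.1 points above my reckoning, which rested on two readings, each with a scatter of 0.5 points. The flask is best stopped near 3.24 h: by 15.0 h it held 49.1 % target beside 46.7 % isomer of the product. The neighbouring flask differed in its charge alone, 0.37 M of substrate. Carrying the price of charge from the dusk reading down to that charge gave 80.4 %, and that neighbour reached 80.3 %.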